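**Retrosynthetic overview**
- The strategy rests on the trans-fused decalin (ring A: C1–C5 and C10; ring B: C5–C10) that carries the exocyclic C8=C17 methylene next to C9 and the equatorial, oxygenated C18 on quaternary C4. The methylene is what an allylsilane terminator leaves behind, and the C18 site is where the E-hydroxymethyl of an epoxidised allylic alcohol lands in a chair–chair fold.
- Late stage: the C18 acetate, the free C15 acid and the C3 methylene go back to a 3β-hydroxy 18-silyl ether methyl ester (the C3 hydroxyl is removed by radical deoxygenation).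
- Key disconnection: C4–C5 and C9–C10 are cut together, which unfolds both rings to one acyclic (2S,3S)-epoxy E-ene Z-allylsilane chain. In the forward direction ring A closes first and leads into ring B in the same operation; no carbocycle exists before that.
- The chain is cut at C9–C11 and C5–C6 (two sp3–sp2 Negishi couplings, C9–C11 first) into an epoxy vinyl iodide (from 4-pentyn-1-ol), a Z-iodoalkenyl allylsilane (from 3-butyn-1-ol) and a C11–C15 iodo ester from methyl hydrogen (R)-3-methylglutarate, which supplies C13.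

Key step: step 15

Remark: labdane numbering is used for all intermediates (C18 = the 4α CH2O carbon, C19 = the 4β methyl, C20 = the C10 methyl, C17 = the exocyclic methylene carbon); the target is (4R,5R,9S,10R,13S).

**Route**

Step 1
Reactants: 1 4-pentyn-1-ol; 2 ethyl 2-(triphenylphosphoranylidene)propanoate
Product: 4 ethyl (E)-2-methylhept-2-en-6-ynoate, via 4-pentynal 3 (not isolated)
Conditions: PhI(OAc)2 (1.1 equiv), TEMPO (10 mol %), CH2Cl2, rt; then 2 (1.2 equiv), rt
Reagents that add atoms: none
Why: The nitroxyl-catalysed alcohol oxidation stops at the volatile aldehyde, which is trapped in the same flask by the stabilised, α-branched ylide in an E-selective Wittig olefination, so the ester carbon (future C18) ends trans to the chain.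

Step 2
Reactants: 4 ethyl (E)-2-methylhept-2-en-6-ynoate
Product: 5 (E)-2-methylhept-2-en-6-yn-1-ol
Conditions: i-Bu2AlH (2.2 equiv), CH2Cl2, −78 → 0 °C; aq. potassium sodium tartrate work-up
Reagents that add atoms: none
Why: Low-temperature hydride 1,2-reduction of the enoate (ester reduction) should give the allylic alcohol without touching the terminal alkyne or the alkene geometry.

Step 3
Reactants: 5 (E)-2-methylhept-2-en-6-yn-1-ol; 6 trimethylaluminium
Product: 8 (2E,6E)-7-iodo-2,6-dimethylhepta-2,6-dien-1-ol, via (E)-alkenyldimethylalane 7 (not isolated)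
Conditions: 6 (3 equiv), Cp2ZrCl2 (0.3 equiv), CH2Cl2, 0 °C → rt; then I2, THF, −30 → 0 °C; aq. NaHCO3/Na2S2O3 work-up
Reagents that add atoms: iodine, [I][I]
Why: Zirconium-catalysed syn-methylalumination (Negishi carboalumination) of the terminal alkyne, the hydroxyl being masked in the flask as its aluminium alkoxide, puts CH3 (C20) on the internal carbon and aluminium cis to it on C5, and iodinolysis with retention should give the E-vinyl iodide.

Step 4
Reactants: 8 (2E,6E)-7-iodo-2,6-dimethylhepta-2,6-dien-1-ol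
Product: 9 [(2S,3S)-3-[(E)-4-iodo-3-methylbut-3-en-1-yl]-2-methyloxiran-2-yl]methanol
Conditions: Ti(OiPr)4 (10 mol %), L-(+)-diethyl tartrate (12 mol %), t-BuOOH (2 equiv), 4 Å molecular sieves, CH2Cl2, −20 °C
Reagents that add atoms: tert-butyl hydroperoxide, CC(C)(C)OO
Why: In the Sharpless asymmetric epoxidation the titanium tartrate delivers oxygen only to the alkene of the allylic alcohol, and L-(+)-diethyl tartrate directs it to the face that gives the (2S,3S)-epoxide of an E-2-methyl-2-alken-1-ol, which sets C4 and C3; the non-allylic vinyl iodide is not oxidised.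

Step 5
Reactants: 9 [(2S,3S)-3-[(E)-4-iodo-3-methylbut-3-en-1-yl]-2-methyloxiran-2-yl]methanol
Product: 10 tert-butyl{[(2S,3S)-3-[(E)-4-iodo-3-methylbut-3-en-1-yl]-2-methyloxiran-2-yl]methoxy}diphenylsilane
Conditions: t-BuPh2SiCl (1.2 equiv), imidazole (2 equiv), CH2Cl2, 0 °C → rt
Reagents that add atoms: tert-butyl(chloro)diphenylsilane, CC(C)(C)[Si](Cl)(c1ccccc1)c1ccccc1
Why: Imidazole-promoted silylation of the primary hydroxyl is mild enough to avoid epoxide migration and installs a bulky, non-participating ether on C18.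

Step 6
Reactants: 11 3-butyn-1-ol
Product: 12 (but-3-yn-1-yloxy)(tert-butyl)dimethylsilane
Conditions: t-BuMe2SiCl (1.1 equiv), imidazole (2 equiv), CH2Cl2, rt
Reagents that add atoms: tert-butyl(chloro)dimethylsilane, CC(C)(C)[Si](C)(C)Cl
Why: Standard silyl ether formation removes the acidic hydroxyl proton before the organocopper step.

Step 7
Reactants: 12 (but-3-yn-1-yloxy)(tert-butyl)dimethylsilane; 13 (trimethylsilyl)methylmagnesium chloride
Product: 15 (Z)-tert-butyl({4-iodo-3-[(trimethylsilyl)methyl]but-3-en-1-yl}oxy)dimethylsilane, via (Z)-alkenylcopper 14 (not isolated)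
Conditions: 13 (1.5 equiv), CuBr·SMe2 (1.5 equiv), Et2O–THF, −10 °C → rt; then I2 (1 equiv relative to copper), THF, −40 → 0 °C
Reagents that add atoms: iodine, [I][I]
Why: Normant syn-carbocupration of the terminal alkyne by the silylmethylcopper reagent places CH2SiMe3 (C17) on the internal carbon and copper cis to it on C9, and iodinolysis with retention, with iodine kept limiting and cold to spare the allylsilane, should give the Z-iodide.

Step 8
Reactants: 16 methyl hydrogen (R)-3-methylglutarate
Product: 18 (S)-4-methyltetrahydro-2H-pyran-2-one, via (S)-5-hydroxy-3-methylpentanoic acid 17 (not isolated)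
Conditions: LiBH4 (2 equiv), THF, 0 °C → rt; then 2 M HCl; TsOH (cat.), toluene, 80 °C
Reagents that add atoms: none
Why: Borohydride reduces the ester but not the lithium carboxylate (chemoselective ester reduction), and the δ-hydroxy acid lactonises on acidification; the C13 centre lies β to both carbonyls and is untouched.

Step 9
Reactants: 18 (S)-4-methyltetrahydro-2H-pyran-2-one
Product: 20 (R)-5-iodo-3-methylpentanoic acid, via trimethylsilyl (R)-5-iodo-3-methylpentanoate 19 (not isolated)
Conditions: Me3SiI (1.3 equiv), CH2Cl2, rt; then H2O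
Reagents that add atoms: iodotrimethylsilane, C[Si](C)(C)I
Why: Silylation of the lactone carbonyl oxygen followed by SN2 attack of iodide at the primary O-alkyl carbon (C11) opens the ring (iodotrimethylsilane ester cleavage), and the silyl ester hydrolyses on work-up.

Step 10
Reactants: 20 (R)-5-iodo-3-methylpentanoic acid
Product: 21 methyl (R)-5-iodo-3-methylpentanoate
Conditions: MeOH, H2SO4 (cat.), rt
Reagents that add atoms: methanol, CO
Why: Fischer esterification under acid avoids the carboxylate, which would displace the iodide and re-form the lactone.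

Step 11
Reactants: 21 methyl (R)-5-iodo-3-methylpentanoate; 15 (Z)-tert-butyl({4-iodo-3-[(trimethylsilyl)methyl]but-3-en-1-yl}oxy)dimethylsilane
Product: 23 methyl (S,Z)-9-[(tert-butyldimethylsilyl)oxy]-3-methyl-7-[(trimethylsilyl)methyl]non-6-enoate, via alkylzinc iodide 22 (not isolated)
Conditions: Zn dust (activated by BrCH2CH2Br and Me3SiCl), THF, 40 °C; then 15, Pd(PPh3)4 (5 mol %), THF, rt → 45 °C
Reagents that add atoms: none
Why: Zinc insertion into the primary iodide tolerates the ester, and the zerovalent-palladium Negishi sp3–sp2 coupling forms C9–C11 with retention of the alkene geometry, so C11 stays cis to CH2SiMe3.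

Step 12
Reactants: 23 methyl (S,Z)-9-[(tert-butyldimethylsilyl)oxy]-3-methyl-7-[(trimethylsilyl)methyl]non-6-enoate
Product: 24 methyl (S,Z)-9-hydroxy-3-methyl-7-[(trimethylsilyl)methyl]non-6-enoate
Conditions: Bu4NF (1.5 equiv), AcOH (1.5 equiv), THF, 0 °C → rt
Reagents that add atoms: none
Why: Acetic acid-buffered fluoride desilylation cleaves the primary silyl ether without strong acid or naked alkoxide, so the acid-sensitive allylsilane and the ester should survive.

Step 13
Reactants: 24 methyl (S,Z)-9-hydroxy-3-methyl-7-[(trimethylsilyl)methyl]non-6-enoate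
Product: 25 methyl (S,Z)-9-iodo-3-methyl-7-[(trimethylsilyl)methyl]non-6-enoate
Conditions: PPh3 (1.3 equiv), imidazole (1.5 equiv), I2 (1.3 equiv), pre-mixed in CH2Cl2 at 0 °C; then 24, 0 °C
Reagents that add atoms: iodine, [I][I]
Why: In the Appel-type iodination the iodine is bound as the iodophosphonium salt before the alcohol is added, so the primary hydroxyl is displaced by SN2 while the nucleophilic allylsilane does not meet free iodine.

Step 14
Reactants: 25 methyl (S,Z)-9-iodo-3-methyl-7-[(trimethylsilyl)methyl]non-6-enoate; 10 tert-butyl{[(2S,3S)-3-[(E)-4-iodo-3-methylbut-3-en-1-yl]-2-methyloxiran-2-yl]methoxy}diphenylsilane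
Product: 27 methyl (3S,6Z,10E)-13-[(2S,3S)-3-{[(tert-butyldiphenylsilyl)oxy]methyl}-3-methyloxiran-2-yl]-3,11-dimethyl-7-[(trimethylsilyl)methyl]trideca-6,10-dienoate, via alkylzinc iodide 26 (not isolated)
Conditions: Zn dust (activated by BrCH2CH2Br and Me3SiCl), THF, 35 °C; then 10, Pd(PPh3)4 (5 mol %), THF, rt
Reagents that add atoms: none
Why: A second Negishi sp3–sp2 coupling forms C5–C6 with retention of the E geometry; in THF at room temperature the alkylzinc halide should leave the epoxide, the ester and both silyl groups alone.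

Step 15
Reactants: 27 methyl (3S,6Z,10E)-13-[(2S,3S)-3-{[(tert-butyldiphenylsilyl)oxy]methyl}-3-methyloxiran-2-yl]-3,11-dimethyl-7-[(trimethylsilyl)methyl]trideca-6,10-dienoate
Product: 28 methyl (3S,4R,5R,9S,10R,13S)-18-[(tert-butyldiphenylsilyl)oxy]-3β-hydroxylabd-8(17)-en-15-oate
Conditions: MeAlCl2 (2.5 equiv), CH2Cl2, −78 °C; aq. NaHCO3 quench
Reagents that add atoms: none
Why: MeAlCl2 binds the epoxide oxygen and the C4–O bond ionises as C5 of the E C5=C10 alkene attacks C4 from the backside, the developing C10 cation is captured by C9 of the allylsilane, and the β-silyl cation at C8 collapses by loss of the silyl group to leave only the exocyclic C8=C17 alkene, the aluminium alkoxide giving the 3β-hydroxyl on work-up. The closest known reaction type is the Lewis acid-promoted, epoxide-initiated and allylsilane-terminated cationic polyene bicyclisation that gives trans-decalins with an 8(17)-methylene. Ring A (bond C4–C5) closes 6-endo at the alkene with endo opening of the epoxide at its tertiary carbon, and ring B (bond C9–C10) closes 6-endo at the allylsilane. C3 keeps the configuration set in step 4 and sits equatorial, C4 is set by stereospecific inversion so that the E-derived CH2OSi (C18) is equatorial and CH3 (C19) axial, C5 and C10 are set by anti addition across the E alkene in a chair (trans ring fusion, C20 axial), and C9 is set by the Z allylsilane geometry, which places C11 equatorial in the chair of ring B. The step needs opening at tertiary C4 and not at C3, a chair–chair fold and a single alkene regioisomer; these are secured by the greater cation stability at C4, by the trans-epoxide with the two defined alkene geometries and the equatorial preference of the aluminium-bound C3 oxygen, and by the β-silicon effect, while the bulky silyl ether on C18 cannot participate and the ester only consumes a further equivalent of Lewis acid.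

Step 16
Reactants: 28 methyl (3S,4R,5R,9S,10R,13S)-18-[(tert-butyldiphenylsilyl)oxy]-3β-hydroxylabd-8(17)-en-15-oate
Product: 29 methyl (3S,4R,5R,9S,10R,13S)-18-[(tert-butyldiphenylsilyl)oxy]-3β-[(1H-imidazol-1-ylcarbonothioyl)oxy]labd-8(17)-en-15-oate
Conditions: 1,1'-thiocarbonyldiimidazole (3 equiv), DMAP (0.3 equiv), ClCH2CH2Cl, 80 °C
Reagents that add atoms: 1,1'-thiocarbonyldiimidazole, S=C(n1ccnc1)n1ccnc1
Why: Thioacylation of the only free hydroxyl with a small, reactive thiocarbonyl transfer reagent under heating should overcome the hindrance next to quaternary C4 and gives the precursor for radical deoxygenation.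

Step 17
Reactants: 29 methyl (3S,4R,5R,9S,10R,13S)-18-[(tert-butyldiphenylsilyl)oxy]-3β-[(1H-imidazol-1-ylcarbonothioyl)oxy]labd-8(17)-en-15-oate
Product: 30 methyl (4R,5R,9S,10R,13S)-18-[(tert-butyldiphenylsilyl)oxy]labd-8(17)-en-15-oate
Conditions: Bu3SnH (2 equiv), AIBN (0.2 equiv), toluene, 110 °C
Reagents that add atoms: none
Why: In the Barton–McCombie deoxygenation the stannyl radical adds to sulfur, the secondary C3 radical is released and reduced by the tin hydride, and that radical has no alkene within reach for cyclisation, so the C3 carbinol is erased without affecting the exocyclic alkene.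

Step 18
Reactants: 30 methyl (4R,5R,9S,10R,13S)-18-[(tert-butyldiphenylsilyl)oxy]labd-8(17)-en-15-oate
Product: 31 methyl (4R,5R,9S,10R,13S)-18-hydroxylabd-8(17)-en-15-oate
Conditions: Bu4NF (3 equiv), THF, rt → 45 °C
Reagents that add atoms: none
Why: Fluoride desilylation cleaves the neopentyl silyl ether through the strong Si–F bond, with no acid that could move the exocyclic alkene.

Step 19
Reactants: 31 methyl (4R,5R,9S,10R,13S)-18-hydroxylabd-8(17)-en-15-oate
Product: 32 (4R,5R,9S,10R,13S)-18-hydroxylabd-8(17)-en-15-oic acid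
Conditions: LiOH (5 equiv), THF–MeOH–H2O, rt → 40 °C; then 1 M HCl to pH 3, 0 °C
Reagents that add atoms: lithium hydroxide, [Li+].[OH-]
Why: Saponification of the unhindered methyl ester is done before acetylation, because the C18 acetate would not survive it; C13 is β to the carbonyl and cannot epimerise.

Step 20
Reactants: 32 (4R,5R,9S,10R,13S)-18-hydroxylabd-8(17)-en-15-oic acid
Product: 34 (4R,5R,9S,10R,13S)-18-acetoxylabd-8(17)-en-15-oic acid, via mixed acetic anhydride 33 (not isolated)
Conditions: Ac2O (4 equiv), pyridine, DMAP (0.1 equiv), CH2Cl2, rt; then H2O, pyridine–THF, rt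
Reagents that add atoms: acetic anhydride, CC(=O)OC(C)=O
Why: DMAP-catalysed acetylation esterifies the neopentyl primary hydroxyl, and the mixed anhydride formed at the carboxyl group is hydrolysed at its unhindered acetyl carbonyl on aqueous work-up, which returns the free C15 acid.

**Compound list**

1 | 4-pentyn-1-ol | C#CCCCO | starting material
2 | ethyl 2-(triphenylphosphoranylidene)propanoate | CCOC(=O)C(C)=P(c1ccccc1)(c1ccccc1)c1ccccc1 | starting material
3 | 4-pentynal | C#CCCC=O | intermediate
4 | ethyl (E)-2-methylhept-2-en-6-ynoate | C#CCC/C=C(\C)C(=O)OCC | intermediate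
5 | (E)-2-methylhept-2-en-6-yn-1-ol | C#CCC/C=C(\C)CO | intermediate
6 | trimethylaluminium | C[Al](C)C | starting material
7 | dimethyl[(1E,5E)-7-[(dimethylalumanyl)oxy]-2,6-dimethylhepta-1,5-dien-1-yl]alumane | C[Al](C)/C=C(\C)CC/C=C(\C)CO[Al](C)C | intermediate
8 | (2E,6E)-7-iodo-2,6-dimethylhepta-2,6-dien-1-ol | I/C=C(\C)CC/C=C(\C)CO | intermediate
9 | [(2S,3S)-3-[(E)-4-iodo-3-methylbut-3-en-1-yl]-2-methyloxiran-2-yl]methanol | OC[C@]1(C)O[C@H]1CC/C(C)=C/I | intermediate
10 | tert-butyl{[(2S,3S)-3-[(E)-4-iodo-3-methylbut-3-en-1-yl]-2-methyloxiran-2-yl]methoxy}diphenylsilane | CC(C)(C)[Si](c1ccccc1)(c1ccccc1)OC[C@]2(C)O[C@H]2CC/C(C)=C/I | intermediate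
11 | 3-butyn-1-ol | C#CCCO | starting material
12 | (but-3-yn-1-yloxy)(tert-butyl)dimethylsilane | C#CCCO[Si](C)(C)C(C)(C)C | intermediate
13 | (trimethylsilyl)methylmagnesium chloride | C[Si](C)(C)C[Mg]Cl | starting material
14 | {(Z)-4-[(tert-butyldimethylsilyl)oxy]-2-[(trimethylsilyl)methyl]but-1-en-1-yl}copper | CC(C)(C)[Si](C)(C)OCC/C(C[Si](C)(C)C)=C/[Cu] | intermediate
15 | (Z)-tert-butyl({4-iodo-3-[(trimethylsilyl)methyl]but-3-en-1-yl}oxy)dimethylsilane | CC(C)(C)[Si](C)(C)OCC/C(C[Si](C)(C)C)=C/I | intermediate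
16 | methyl hydrogen (R)-3-methylglutarate | COC(=O)C[C@H](C)CC(=O)O | starting material
17 | (S)-5-hydroxy-3-methylpentanoic acid | OCC[C@H](C)CC(=O)O | intermediate
18 | (S)-4-methyltetrahydro-2H-pyran-2-one | O=C1C[C@@H](C)CCO1 | intermediate
19 | trimethylsilyl (R)-5-iodo-3-methylpentanoate | ICC[C@H](C)CC(=O)O[Si](C)(C)C | intermediate
20 | (R)-5-iodo-3-methylpentanoic acid | ICC[C@H](C)CC(=O)O | intermediate
21 | methyl (R)-5-iodo-3-methylpentanoate | ICC[C@H](C)CC(=O)OC | intermediate
22 | [(R)-5-methoxy-3-methyl-5-oxopentyl]zinc iodide | I[Zn]CC[C@H](C)CC(=O)OC | intermediate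
23 | methyl (S,Z)-9-[(tert-butyldimethylsilyl)oxy]-3-methyl-7-[(trimethylsilyl)methyl]non-6-enoate | CC(C)(C)[Si](C)(C)OCC/C(C[Si](C)(C)C)=C/CC[C@H](C)CC(=O)OC | intermediate
24 | methyl (S,Z)-9-hydroxy-3-methyl-7-[(trimethylsilyl)methyl]non-6-enoate | OCC/C(C[Si](C)(C)C)=C/CC[C@H](C)CC(=O)OC | intermediate
25 | methyl (S,Z)-9-iodo-3-methyl-7-[(trimethylsilyl)methyl]non-6-enoate | ICC/C(C[Si](C)(C)C)=C/CC[C@H](C)CC(=O)OC | intermediate
26 | [(3Z,7S)-9-methoxy-7-methyl-9-oxo-3-[(trimethylsilyl)methyl]non-3-en-1-yl]zinc iodide | I[Zn]CC/C(C[Si](C)(C)C)=C/CC[C@H](C)CC(=O)OC | intermediate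
27 | methyl (3S,6Z,10E)-13-[(2S,3S)-3-{[(tert-butyldiphenylsilyl)oxy]methyl}-3-methyloxiran-2-yl]-3,11-dimethyl-7-[(trimethylsilyl)methyl]trideca-6,10-dienoate | CC(C)(C)[Si](c1ccccc1)(c1ccccc1)OC[C@]2(C)O[C@H]2CC/C(C)=C/CC/C(C[Si](C)(C)C)=C/CC[C@H](C)CC(=O)OC | intermediate
28 | methyl (3S,4R,5R,9S,10R,13S)-18-[(tert-butyldiphenylsilyl)oxy]-3β-hydroxylabd-8(17)-en-15-oate | C=C1CC[C@H]2[C@](C)(CO[Si](c3ccccc3)(c3ccccc3)C(C)(C)C)[C@@H](O)CC[C@]2(C)[C@H]1CC[C@H](C)CC(=O)OC | intermediate
29 | methyl (3S,4R,5R,9S,10R,13S)-18-[(tert-butyldiphenylsilyl)oxy]-3β-[(1H-imidazol-1-ylcarbonothioyl)oxy]labd-8(17)-en-15-oate | C=C1CC[C@H]2[C@](C)(CO[Si](c3ccccc3)(c3ccccc3)C(C)(C)C)[C@@H](OC(=S)n3ccnc3)CC[C@]2(C)[C@H]1CC[C@H](C)CC(=O)OC | intermediate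
30 | methyl (4R,5R,9S,10R,13S)-18-[(tert-butyldiphenylsilyl)oxy]labd-8(17)-en-15-oate | C=C1CC[C@H]2[C@](C)(CO[Si](c3ccccc3)(c3ccccc3)C(C)(C)C)CCC[C@]2(C)[C@H]1CC[C@H](C)CC(=O)OC | intermediate
31 | methyl (4R,5R,9S,10R,13S)-18-hydroxylabd-8(17)-en-15-oate | C=C1CC[C@H]2[C@](C)(CO)CCC[C@]2(C)[C@H]1CC[C@H](C)CC(=O)OC | intermediate
32 | (4R,5R,9S,10R,13S)-18-hydroxylabd-8(17)-en-15-oic acid | C=C1CC[C@H]2[C@](C)(CO)CCC[C@]2(C)[C@H]1CC[C@H](C)CC(=O)O | intermediate
33 | acetic (4R,5R,9S,10R,13S)-18-acetoxylabd-8(17)-en-15-oic anhydride | C=C1CC[C@H]2[C@](C)(COC(C)=O)CCC[C@]2(C)[C@H]1CC[C@H](C)CC(=O)OC(C)=O | intermediate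
34 | (4R,5R,9S,10R,13S)-18-acetoxylabd-8(17)-en-15-oic acid | C=C1CC[C@H]2[C@](C)(COC(C)=O)CCC[C@]2(C)[C@H]1CC[C@H](C)CC(=O)O | target

**Step count**
Total step count: 20
Longest linear sequence: 13 steps (steps 8 to 20, from 16)

**Steps most likely to fail**

Step 15. The cationic cascade may stop after ring A has closed, or the Lewis acid may rearrange the inductively deactivated epoxide or strip the silyl terminator before ring B closes. The fallback moves the ring closure to the radical manifold on a silicon-free chain; it sets out from 12 and comes back at 28.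
- From 12, zirconium-catalysed methylalumination with 6 (Cp2ZrCl2) and iodinolysis would give (E)-tert-butyl[(4-iodo-3-methylbut-3-en-1-yl)oxy]dimethylsilane F1.
- Negishi coupling of F1 with the zinc reagent 22 would give methyl (S,E)-9-[(tert-butyldimethylsilyl)oxy]-3,7-dimethylnon-6-enoate F2.
- Buffered fluoride would free methyl (S,E)-9-hydroxy-3,7-dimethylnon-6-enoate F3, and Appel iodination would give methyl (S,E)-9-iodo-3,7-dimethylnon-6-enoate F4.
- Zinc insertion would give [(3E,7S)-9-methoxy-3,7-dimethyl-9-oxonon-3-en-1-yl]zinc iodide F5, and Negishi coupling with 10 would give methyl (3S,6E,10E)-13-[(2S,3S)-3-{[(tert-butyldiphenylsilyl)oxy]methyl}-3-methyloxiran-2-yl]-3,7,11-trimethyltrideca-6,10-dienoate F6.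
- Titanocene monochloride Cp2TiCl (trivalent titanium, made from Cp2TiCl2 and Mn dust in THF) would open the epoxide of F6 homolytically to the tertiary C4 radical. This radical should close ring A and then ring B in a chair–chair array, and a second Cp2TiCl should turn the tertiary C8 radical into the exocyclic alkene by β-hydride elimination, giving 28.
- C4 would then be set by the equatorial preference of the bulky silyloxymethyl group and not by inversion, so a C4 epimer might have to be separated.

Step 14. The zinc halide or the palladium catalyst may open or rearrange the trisubstituted epoxide, or slow transmetalation may let the alkylzinc be protonated. The fallback forms C5–C6 before the epoxide exists; it sets out from 8 and comes back at 27.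
- Silylation of 8 would give tert-butyl{[(2E,6E)-7-iodo-2,6-dimethylhepta-2,6-dien-1-yl]oxy}dimethylsilane F7.
- Negishi coupling of F7 with the zinc reagent 26 would give methyl (3S,6Z,10E,14E)-16-[(tert-butyldimethylsilyl)oxy]-3,11,15-trimethyl-7-[(trimethylsilyl)methyl]hexadeca-6,10,14-trienoate F8.
- Buffered fluoride would free methyl (3S,6Z,10E,14E)-16-hydroxy-3,11,15-trimethyl-7-[(trimethylsilyl)methyl]hexadeca-6,10,14-trienoate F9.
- Sharpless epoxidation with L-(+)-diethyl tartrate, which touches only the alkene of the allylic alcohol, would give methyl (3S,6Z,10E)-13-[(2S,3S)-3-(hydroxymethyl)-3-methyloxiran-2-yl]-3,11-dimethyl-7-[(trimethylsilyl)methyl]trideca-6,10-dienoate F10.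
- Silylation of F10 with t-BuPh2SiCl and imidazole would give 27.

Step 16. The hydroxyl next to quaternary C4 may resist thioacylation, or the thiocarbonyl derivative may undergo thermal syn-elimination in step 17 instead of radical cleavage. The fallback removes the oxygen through the ketone; it sets out from 28 and comes back at 30.
- Dess–Martin oxidation of 28 would give methyl (4R,5R,9S,10R,13S)-18-[(tert-butyldiphenylsilyl)oxy]-3-oxolabd-8(17)-en-15-oate F11.
- Condensation with p-toluenesulfonohydrazide would give the 3-(p-toluenesulfonyl)hydrazone of methyl (4R,5R,9S,10R,13S)-18-[(tert-butyldiphenylsilyl)oxy]-3-oxolabd-8(17)-en-15-oate F12.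
- Reduction of F12 with catecholborane followed by sodium acetate trihydrate, which leaves the ester and the alkene alone, would give the C3 methylene compound 30 by loss of sulfinate and dinitrogen.

**Further compounds**
F1 | step 15 | (E)-tert-butyl[(4-iodo-3-methylbut-3-en-1-yl)oxy]dimethylsilane | CC(C)(C)[Si](C)(C)OCC/C(C)=C/I
F2 | step 15 | methyl (S,E)-9-[(tert-butyldimethylsilyl)oxy]-3,7-dimethylnon-6-enoate | CC(C)(C)[Si](C)(C)OCC/C(C)=C/CC[C@H](C)CC(=O)OC
F3 | step 15 | methyl (S,E)-9-hydroxy-3,7-dimethylnon-6-enoate | OCC/C(C)=C/CC[C@H](C)CC(=O)OC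
F4 | step 15 | methyl (S,E)-9-iodo-3,7-dimethylnon-6-enoate | ICC/C(C)=C/CC[C@H](C)CC(=O)OC
F5 | step 15 | [(3E,7S)-9-methoxy-3,7-dimethyl-9-oxonon-3-en-1-yl]zinc iodide | I[Zn]CC/C(C)=C/CC[C@H](C)CC(=O)OC
F6 | step 15 | methyl (3S,6E,10E)-13-[(2S,3S)-3-{[(tert-butyldiphenylsilyl)oxy]methyl}-3-methyloxiran-2-yl]-3,7,11-trimethyltrideca-6,10-dienoate | CC(C)(C)[Si](c1ccccc1)(c1ccccc1)OC[C@]2(C)O[C@H]2CC/C(C)=C/CC/C(C)=C/CC[C@H](C)CC(=O)OC
F7 | step 14 | tert-butyl{[(2E,6E)-7-iodo-2,6-dimethylhepta-2,6-dien-1-yl]oxy}dimethylsilane | CC(C)(C)[Si](C)(C)OC/C(C)=C/CC/C(C)=C/I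
F8 | step 14 | methyl (3S,6Z,10E,14E)-16-[(tert-butyldimethylsilyl)oxy]-3,11,15-trimethyl-7-[(trimethylsilyl)methyl]hexadeca-6,10,14-trienoate | CC(C)(C)[Si](C)(C)OC/C(C)=C/CC/C(C)=C/CC/C(C[Si](C)(C)C)=C/CC[C@H](C)CC(=O)OC
F9 | step 14 | methyl (3S,6Z,10E,14E)-16-hydroxy-3,11,15-trimethyl-7-[(trimethylsilyl)methyl]hexadeca-6,10,14-trienoate | OC/C(C)=C/CC/C(C)=C/CC/C(C[Si](C)(C)C)=C/CC[C@H](C)CC(=O)OC
F10 | step 14 | methyl (3S,6Z,10E)-13-[(2S,3S)-3-(hydroxymethyl)-3-methyloxiran-2-yl]-3,11-dimethyl-7-[(trimethylsilyl)methyl]trideca-6,10-dienoate | OC[C@]1(C)O[C@H]1CC/C(C)=C/CC/C(C[Si](C)(C)C)=C/CC[C@H](C)CC(=O)OC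
F11 | step 16 | methyl (4R,5R,9S,10R,13S)-18-[(tert-butyldiphenylsilyl)oxy]-3-oxolabd-8(17)-en-15-oate | C=C1CC[C@H]2[C@](C)(CO[Si](c3ccccc3)(c3ccccc3)C(C)(C)C)C(=O)CC[C@]2(C)[C@H]1CC[C@H](C)CC(=O)OC
F12 | step 16 | 3-(p-toluenesulfonyl)hydrazone of methyl (4R,5R,9S,10R,13S)-18-[(tert-butyldiphenylsilyl)oxy]-3-oxolabd-8(17)-en-15-oate | C=C1CC[C@H]2[C@](C)(CO[Si](c3ccccc3)(c3ccccc3)C(C)(C)C)C(=NNS(=O)(=O)c3ccc(C)cc3)CC[C@]2(C)[C@H]1CC[C@H](C)CC(=O)OC
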